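The ester groups are removed first. The ten-membered ring is then opened at both bonds of the C1 carbonyl (C1–C2 and C1–C10), which releases CO. The seco chain is cut at C6–C7 and C7–C8, and the lactone at O–C12.
In the forward direction, a 1,1-dibromoalkene carrying C11–C13 acts as a C7 gem-dianion. It is joined first to the C2–C6 epoxy aldehyde and then to the C8–C10 iodoenal.
The oxirane ring is present from step 1. Oxidative lactonisation closes the butenolide ring, and the carbonylative coupling closes the carbocycle last.
C4/C5 come from Sharpless epoxidation with D-(−)-tartrate, C6 from Cornforth-type addition to the cis-epoxy aldehyde, C8 from CBS reduction, and C10 from protonation of the C1–C10 enolate.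
The enabling feature is that C1 is the only carbonyl carbon of the ten-membered ring. It lies between the plain C2 methylene and the methyl-bearing C10, opposite the crowded C4–C8 arc (cis-oxirane ring, butenolide ring), and carries only oxygen, so it can enter as CO between boron on C2 and iodine on C10.

Key step: step 16

Assumption: germacrane numbers are used for all intermediates (C14 = methyl on C10, C15 = methyl on C4), and peripheral protonation of the ten-membered C1–C10 enolate is taken to favour the 10S epimer.

Step 1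
Reactants: 1 (Z)-3-methylpent-2-en-4-yn-1-ol
Product: 2 [(2R,3S)-3-ethynyl-3-methyloxiran-2-yl]methanol
Conditions: Ti(OiPr)4 (10 mol %), D-(−)-diisopropyl tartrate (13 mol %), t-BuOOH, 4 Å MS, CH2Cl2, −20 °C
Reagents that add atoms: tert-butyl hydroperoxide, CC(C)(C)OO
Why: Sharpless asymmetric epoxidation of a Z-trisubstituted allylic alcohol, in which the D-(−)-tartrate/titanium catalyst delivers oxygen to the face that gives 4S,5R and the Z-alkene places C3 and C6 cis on the oxirane; the alkyne is kept here because an ethynyl oxirane should resist titanium-induced opening better than the vinyl oxirane.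

Step 2
Reactants: 2 [(2R,3S)-3-ethynyl-3-methyloxiran-2-yl]methanol
Product: 3 [(2R,3S)-3-ethenyl-3-methyloxiran-2-yl]methanol
Conditions: H2 (1 atm), Pd/CaCO3 poisoned with Pb(OAc)2, quinoline, EtOAc, rt
Reagents that add atoms: none
Why: Lindlar-type semihydrogenation should stop at the terminal alkene on the lead-poisoned, quinoline-moderated palladium surface and leave the oxirane and both stereocentres untouched.

Step 3
Reactants: 3 [(2R,3S)-3-ethenyl-3-methyloxiran-2-yl]methanol
Product: 4 (2S,3S)-3-ethenyl-3-methyloxirane-2-carbaldehyde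
Conditions: Dess–Martin periodinane, pyridine, CH2Cl2, 0 °C
Reagents that add atoms: none
Why: Dess–Martin oxidation buffered with pyridine turns the primary alcohol into the C6 aldehyde under near-neutral conditions that the acid-labile tertiary vinyl oxirane should tolerate, and the oxirane C–H at C5 is not prone to epimerisation (the descriptor at C5 changes only through CIP ranking).

Step 4
Reactants: 5 but-2-yn-1-ol
Product: 6 (Z)-3-iodobut-2-en-1-ol
Conditions: NaAlH2(OCH2CH2OMe)2, THF, 0 °C to rt; then I2, −78 °C
Reagents that add atoms: iodine, II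
Why: Hydroxyl-directed trans-hydroalumination of the propargylic alcohol places aluminium on the distal carbon inside a five-membered alkoxyaluminate, and iodinolysis with retention gives the Z-iodoalkene with C8 and iodine cis.

Step 5
Reactants: 6 (Z)-3-iodobut-2-en-1-ol
Product: 7 (Z)-3-iodobut-2-enal
Conditions: MnO2, CH2Cl2, rt
Reagents that add atoms: none
Why: Allylic oxidation with MnO2 is neutral and heterogeneous, so the Z geometry of the β-iodo enal should be kept.

Step 6
Reactants: 8 methyl 2-(hydroxymethyl)prop-2-enoate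
Product: 9 methyl 2-{[(tert-butyldimethylsilyl)oxy]methyl}prop-2-enoate
Conditions: TBSCl, imidazole, CH2Cl2, rt
Reagents that add atoms: tert-butyldimethylsilyl chloride, CC(C)(C)[Si](C)(C)Cl
Why: Standard silylation of a primary alcohol masks the C13 oxygen as an ether that zerovalent palladium cannot ionise later.

Step 7
Reactants: 9 methyl 2-{[(tert-butyldimethylsilyl)oxy]methyl}prop-2-enoate
Product: 10 methyl 3-[(tert-butyldimethylsilyl)oxy]-2-oxopropanoate
Conditions: O3, CH2Cl2, −78 °C; then Me2S
Reagents that add atoms: ozone, [O-][O+]=O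
Why: Ozonolysis with reductive work-up cleaves the 1,1-disubstituted alkene to the α-keto ester, whose ketone carbon is C11.

Step 8
Reactants: 10 methyl 3-[(tert-butyldimethylsilyl)oxy]-2-oxopropanoate
Product: 11 methyl 3,3-dibromo-2-{[(tert-butyldimethylsilyl)oxy]methyl}prop-2-enoate
Conditions: CBr4, PPh3, CH2Cl2, 0 °C
Reagents that add atoms: carbon tetrabromide, BrC(Br)(Br)Br
Why: Ramirez dibromoolefination works well on the activated ketone of an α-keto ester and brings in C7 as an alkene carbon with two exchangeable bromines.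

Step 9
Reactants: 11 methyl 3,3-dibromo-2-{[(tert-butyldimethylsilyl)oxy]methyl}prop-2-enoate
Product: 12 3,3-dibromo-2-{[(tert-butyldimethylsilyl)oxy]methyl}prop-2-en-1-ol
Conditions: i-Bu2AlH (2.2 equiv), CH2Cl2, −78 °C
Reagents that add atoms: none
Why: i-Bu2AlH reduces the conjugated ester by 1,2-addition to the allylic alcohol without touching the vinylic C–Br bonds or the silyl ether, and the freed C12 hydroxyl serves as directing group and later as lactone carbon.

Step 10
Reactants: 12 3,3-dibromo-2-{[(tert-butyldimethylsilyl)oxy]methyl}prop-2-en-1-ol; 4 (2S,3S)-3-ethenyl-3-methyloxirane-2-carbaldehyde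
Product: 14 (1S,2Z)-2-bromo-3-{[(tert-butyldimethylsilyl)oxy]methyl}-1-[(2R,3S)-3-ethenyl-3-methyloxiran-2-yl]but-2-ene-1,4-diol, via chelated bromolithio carbenoid 13 (not isolated)
Conditions: n-BuLi (2.0 equiv), THF–Et2O, −100 °C; then 4; then H2O
Reagents that add atoms: none
Why: After deprotonation, bromine–lithium exchange should take the bromine cis to the CH2OLi group because the 1-bromo-1-lithioalkene is held in a five-membered chelate, and 1,2-addition to the cis-epoxy aldehyde should follow the Cornforth (polar Felkin–Anh) model, with attack past H-5 and away from quaternary C4, to give the erythro carbinol with C6 cis to C12 (6S by CIP because of bromine, the same spatial sense as 6R in the target).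

Step 11
Reactants: 14 (1S,2Z)-2-bromo-3-{[(tert-butyldimethylsilyl)oxy]methyl}-1-[(2R,3S)-3-ethenyl-3-methyloxiran-2-yl]but-2-ene-1,4-diol; 7 (Z)-3-iodobut-2-enal
Product: 16 (2E,5Z)-2-{[(tert-butyldimethylsilyl)oxy]methyl}-3-{(R)-[(2R,3S)-3-ethenyl-3-methyloxiran-2-yl](hydroxy)methyl}-6-iodohepta-2,5-diene-1,4-diol (both C8 epimers), via trilithiated alkenyllithium 15 (not isolated)
Conditions: t-BuLi (4.1 equiv), THF, −78 °C; then 7; then H2O
Reagents that add atoms: none
Why: The second bromine–lithium exchange proceeds with retention to a configurationally stable alkenyllithium that should add 1,2 to the enal faster than it exchanges with the vinylic iodide, so C8 ends up cis to C13, and the uncontrolled C8 carbinol does not matter because it is oxidised in the next step.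

Step 12
Reactants: 16 (2E,5Z)-2-{[(tert-butyldimethylsilyl)oxy]methyl}-3-{(R)-[(2R,3S)-3-ethenyl-3-methyloxiran-2-yl](hydroxy)methyl}-6-iodohepta-2,5-diene-1,4-diol
Product: 18 (5R)-3-{[(tert-butyldimethylsilyl)oxy]methyl}-5-[(2R,3S)-3-ethenyl-3-methyloxiran-2-yl]-4-[(2Z)-3-iodobut-2-enoyl]furan-2(5H)-one, via lactol 17 (not isolated)
Conditions: MnO2 (activated, excess), CH2Cl2, rt
Reagents that add atoms: none
Why: Oxidative lactonisation of a (Z)-2-ene-1,4-diol, in which MnO2 takes the primary allylic C12 alcohol to the enal, the cis C6 hydroxyl closes the lactol and this is oxidised on to the butenolide, while the doubly allylic C8 carbinol goes to the dienone, all under neutral conditions that suit the vinyl oxirane.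

Step 13
Reactants: 18 (5R)-3-{[(tert-butyldimethylsilyl)oxy]methyl}-5-[(2R,3S)-3-ethenyl-3-methyloxiran-2-yl]-4-[(2Z)-3-iodobut-2-enoyl]furan-2(5H)-one
Product: 19 (5R)-3-{[(tert-butyldimethylsilyl)oxy]methyl}-5-[(2R,3S)-3-ethenyl-3-methyloxiran-2-yl]-4-[(1R,2Z)-1-hydroxy-3-iodobut-2-en-1-yl]furan-2(5H)-one
Conditions: (S)-2-methyl-CBS-oxazaborolidine (0.5 equiv), catecholborane, toluene, −78 °C
Reagents that add atoms: none
Why: Corey–Bakshi–Shibata reduction, in which the fully substituted butenolide carbon C7 acts as the large group and the CH=C(CH3)I arm as the small one, so the (S)-catalyst should deliver hydride to give 8R, and catecholborane at −78 °C spares the terminal alkene, the lactone and the oxirane.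

Step 14
Reactants: 19 (5R)-3-{[(tert-butyldimethylsilyl)oxy]methyl}-5-[(2R,3S)-3-ethenyl-3-methyloxiran-2-yl]-4-[(1R,2Z)-1-hydroxy-3-iodobut-2-en-1-yl]furan-2(5H)-one
Product: 20 (5R)-3-{[(tert-butyldimethylsilyl)oxy]methyl}-4-{(1R,2Z)-1-[(tert-butyldimethylsilyl)oxy]-3-iodobut-2-en-1-yl}-5-[(2R,3S)-3-ethenyl-3-methyloxiran-2-yl]furan-2(5H)-one
Conditions: TBSOTf, 2,6-lutidine, CH2Cl2, −78 °C
Reagents that add atoms: tert-butyldimethylsilyl trifluoromethanesulfonate, CC(C)(C)[Si](C)(C)OS(=O)(=O)C(F)(F)F
Why: Silyl triflate with excess hindered base silylates the crowded C8 carbinol at low temperature, where the oxirane should stay closed, and leaves no allylic ester for palladium to ionise.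

Step 15
Reactants: 20 (5R)-3-{[(tert-butyldimethylsilyl)oxy]methyl}-4-{(1R,2Z)-1-[(tert-butyldimethylsilyl)oxy]-3-iodobut-2-en-1-yl}-5-[(2R,3S)-3-ethenyl-3-methyloxiran-2-yl]furan-2(5H)-one
Product: 21 C2 B-alkyl-9-BBN of 20 (boron on the former terminal vinyl carbon; 4S,5R,6R,8R; C10 (Z)-vinyl iodide), used as its THF solution
Conditions: 9-BBN (1.3 equiv), THF, 0 °C to rt
Reagents that add atoms: 9-borabicyclo[3.3.1]nonane, C1CC2CCCC(C1)B2
Why: Anti-Markovnikov hydroboration with 9-BBN, in which the quaternary C4 reinforces terminal placement of boron so that no β-boryl oxirane prone to fragmentation arises, while the trisubstituted iodoalkene, the tetrasubstituted butenolide alkene, the lactone and the oxirane react far more slowly.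

Step 16
Reactants: 21 C2 B-alkyl-9-BBN with C10 (Z)-vinyl iodide (4S,5R,6R,8R); 22 carbon monoxide
Product: 23 ten-membered (Z)-9,10-enone: 8,13-bis[(tert-butyldimethylsilyl)oxy]-4,5-epoxy-1-oxogermacra-7(11),9-dien-12,6-olide (4S,5R,6R,8R)
Conditions: CO (3 atm), PdCl2(dppf) (15 mol %), K3PO4 (3 equiv), THF–DMF–H2O, 40 °C, 21 added by syringe pump over 12 h (final 1 mM)
Reagents that add atoms: none
Why: Proposed new method: zerovalent palladium inserts into the C10–I bond with retention of the Z geometry, CO inserts to give the C1 acylpalladium iodide, phosphate-activated boron hands C2 over to palladium and reductive elimination forges C1–C2, so that C1–C10 and C1–C2 are both made in one catalytic cycle. The closest known reaction types are the intermolecular carbonylative Suzuki–Miyaura coupling of B-alkyl-9-BBN reagents with 1-iodoalkenes, the B-alkyl Suzuki–Miyaura macrocyclisation without CO and the carbonylative Stille macrocyclisation, but their combination in one ring closure has not been shown. The ten-membered carbocycle closes at the intramolecular transmetalation/reductive-elimination stage through an eleven-membered acylpalladacycle, and the Z-alkene, the cis-oxirane and the flat butenolide act as three turns that bring C2 close to C1. No stereocentre is formed, C4, C5, C6 and C8 are spectators and the alkene geometry is kept. Two selectivities are needed: CO insertion before transmetalation, which CO pressure and the strain of the nine-membered ring from direct coupling should secure, and cyclisation before oligomerisation, which slow addition at millimolar concentration should secure. The substrate is safe toward zerovalent palladium because hydroboration has consumed the vinyl oxirane, both allylic oxygens are silyl ethers rather than esters, and mild K3PO4 spares the acidic C6–H next to the oxirane.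

Step 17
Reactants: 23 ten-membered (Z)-9,10-enone (4S,5R,6R,8R)
Product: 24 8,13-bis[(tert-butyldimethylsilyl)oxy]-4,5-epoxy-1-oxogermacr-7(11)-en-12,6-olide (4S,5R,6R,8R,10S)
Conditions: [(Ph3P)CuH]6 (0.4 equiv), wet toluene, rt
Reagents that add atoms: none
Why: Conjugate reduction with the copper hydride hexamer adds hydride to C9 of the enone while the tetrasubstituted butenolide is too hindered to react, and C10 arises on protonation of the enolate from the outer face of the ring, which the C8 silyl ether and the folded C4–C8 arc should bias toward 10S.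

Step 18
Reactants: 24 8,13-bis[(tert-butyldimethylsilyl)oxy]-4,5-epoxy-1-oxogermacr-7(11)-en-12,6-olide (4S,5R,6R,8R,10S)
Product: 25 4,5-epoxy-8,13-dihydroxy-1-oxogermacr-7(11)-en-12,6-olide (4S,5R,6R,8R,10S)
Conditions: HF·pyridine, pyridine, THF, 0 °C to rt
Reagents that add atoms: none
Why: Pyridine-buffered fluoride cleaves both silyl ethers without base, so neither C10 nor C6–H is deprotonated, and the buffered medium should leave the trisubstituted oxirane closed.

Step 19
Reactants: 25 4,5-epoxy-8,13-dihydroxy-1-oxogermacr-7(11)-en-12,6-olide (4S,5R,6R,8R,10S)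
Product: 26 13-acetoxy-4,5-epoxy-8-hydroxy-1-oxogermacr-7(11)-en-12,6-olide (4S,5R,6R,8R,10S)
Conditions: Ac2O (1.05 equiv), 2,4,6-collidine, CH2Cl2, −20 °C
Reagents that add atoms: acetic anhydride, CC(=O)OC(C)=O
Why: Kinetically selective acylation, in which the unhindered primary C13 alcohol should react well before the secondary C8 alcohol flanked by the tetrasubstituted alkene.

Step 20
Reactants: 26 13-acetoxy-4,5-epoxy-8-hydroxy-1-oxogermacr-7(11)-en-12,6-olide (4S,5R,6R,8R,10S)
Product: 27 CNP0128625.1, 13-acetoxy-4,5-epoxy-8-(methacryloyloxy)-1-oxogermacr-7(11)-en-12,6-olide (4S,5R,6R,8R,10S)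
Conditions: methacrylic anhydride, DMAP, Et3N, CH2Cl2, 0 °C to rt
Reagents that add atoms: methacrylic anhydride, C=C(C)C(=O)OC(=O)C(C)=C
Why: DMAP-catalysed esterification acylates the remaining C8 alcohol with retention at C8 and is placed last because the methacrylate would not survive 9-BBN or copper hydride.

Compound list
1 | (Z)-3-methylpent-2-en-4-yn-1-ol | C#C/C(C)=C\CO | starting material
2 | [(2R,3S)-3-ethynyl-3-methyloxiran-2-yl]methanol | C#C[C@]1(C)O[C@@H]1CO | intermediate
3 | [(2R,3S)-3-ethenyl-3-methyloxiran-2-yl]methanol | C=C[C@]1(C)O[C@@H]1CO | intermediate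
4 | (2S,3S)-3-ethenyl-3-methyloxirane-2-carbaldehyde | C=C[C@]1(C)O[C@@H]1C=O | intermediate
5 | but-2-yn-1-ol | CC#CCO | starting material
6 | (Z)-3-iodobut-2-en-1-ol | C/C(I)=C/CO | intermediate
7 | (Z)-3-iodobut-2-enal | C/C(I)=C/C=O | intermediate
8 | methyl 2-(hydroxymethyl)prop-2-enoate | C=C(CO)C(=O)OC | starting material
9 | methyl 2-{[(tert-butyldimethylsilyl)oxy]methyl}prop-2-enoate | C=C(CO[Si](C)(C)C(C)(C)C)C(=O)OC | intermediate
10 | methyl 3-[(tert-butyldimethylsilyl)oxy]-2-oxopropanoate | COC(=O)C(=O)CO[Si](C)(C)C(C)(C)C | intermediate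
11 | methyl 3,3-dibromo-2-{[(tert-butyldimethylsilyl)oxy]methyl}prop-2-enoate | COC(=O)C(CO[Si](C)(C)C(C)(C)C)=C(Br)Br | intermediate
12 | 3,3-dibromo-2-{[(tert-butyldimethylsilyl)oxy]methyl}prop-2-en-1-ol | OCC(CO[Si](C)(C)C(C)(C)C)=C(Br)Br | intermediate
13 | chelated (Z)-bromolithio carbenoid, lithium alkoxide of 12 with lithium cis to CH2OLi (not isolated) | [Li]OC/C(CO[Si](C)(C)C(C)(C)C)=C(\[Li])Br | intermediate
14 | (1S,2Z)-2-bromo-3-{[(tert-butyldimethylsilyl)oxy]methyl}-1-[(2R,3S)-3-ethenyl-3-methyloxiran-2-yl]but-2-ene-1,4-diol | C=C[C@]1(C)O[C@@H]1[C@H](O)/C(Br)=C(\CO)CO[Si](C)(C)C(C)(C)C | intermediate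
15 | trilithiated alkenyllithium from 14 (C7–Li, C6–OLi, C12–OLi; not isolated) | C=C[C@]1(C)O[C@@H]1[C@H](O[Li])/C([Li])=C(\CO[Li])CO[Si](C)(C)C(C)(C)C | intermediate
16 | seco triol (C6, C8, C12 hydroxyls; C13 silyl ether; 4S,5R,6R; both C8 epimers; C6 cis to C12; 9Z) | C=C[C@]1(C)O[C@@H]1[C@H](O)/C(C(O)/C=C(/C)I)=C(\CO)CO[Si](C)(C)C(C)(C)C | intermediate
17 | C12 lactol of 16 (not isolated) | C=C[C@]1(C)O[C@@H]1[C@@H]1OC(O)C(CO[Si](C)(C)C(C)(C)C)=C1C(O)/C=C(/C)I | intermediate
18 | (5R)-3-{[(tert-butyldimethylsilyl)oxy]methyl}-5-[(2R,3S)-3-ethenyl-3-methyloxiran-2-yl]-4-[(2Z)-3-iodobut-2-enoyl]furan-2(5H)-one | C=C[C@]1(C)O[C@@H]1[C@@H]1OC(=O)C(CO[Si](C)(C)C(C)(C)C)=C1C(=O)/C=C(/C)I | intermediate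
19 | (8R)-alcohol: 4-[(1R,2Z)-1-hydroxy-3-iodobut-2-en-1-yl] analogue of 18 | C=C[C@]1(C)O[C@@H]1[C@@H]1OC(=O)C(CO[Si](C)(C)C(C)(C)C)=C1[C@H](O)/C=C(/C)I | intermediate
20 | 8,13-bis-silyl ether with C2=C3 vinyl group and C10 (Z)-vinyl iodide (4S,5R,6R,8R) | C=C[C@]1(C)O[C@@H]1[C@@H]1OC(=O)C(CO[Si](C)(C)C(C)(C)C)=C1[C@H](O[Si](C)(C)C(C)(C)C)/C=C(/C)I | intermediate
21 | C2 B-alkyl-9-BBN with C10 (Z)-vinyl iodide (4S,5R,6R,8R) | C1CC2CCCC(C1)B2CC[C@]3(C)O[C@@H]3[C@@H]3OC(=O)C(CO[Si](C)(C)C(C)(C)C)=C3[C@H](O[Si](C)(C)C(C)(C)C)/C=C(/C)I | intermediate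
22 | carbon monoxide (C1) | [C-]#[O+] | starting material
23 | ten-membered (Z)-9,10-enone (4S,5R,6R,8R) | CC(C)(C)[Si](C)(C)O[C@@H]1/C=C(/C)C(=O)CC[C@]2(C)O[C@@H]2[C@@H]2OC(=O)C(CO[Si](C)(C)C(C)(C)C)=C21 | intermediate
24 | saturated C1 ketone, 8,13-bis-silyl ether (4S,5R,6R,8R,10S) | CC(C)(C)[Si](C)(C)O[C@@H]1C[C@H](C)C(=O)CC[C@]2(C)O[C@@H]2[C@@H]2OC(=O)C(CO[Si](C)(C)C(C)(C)C)=C21 | intermediate
25 | 8,13-diol (4S,5R,6R,8R,10S) | O[C@@H]1C[C@H](C)C(=O)CC[C@]2(C)O[C@@H]2[C@@H]2OC(=O)C(CO)=C21 | intermediate
26 | 13-acetate, 8-alcohol (4S,5R,6R,8R,10S) | O[C@@H]1C[C@H](C)C(=O)CC[C@]2(C)O[C@@H]2[C@@H]2OC(=O)C(COC(C)=O)=C21 | intermediate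
27 | CNP0128625.1 (4S,5R,6R,8R,10S) | C=C(C)C(=O)O[C@@H]1C[C@H](C)C(=O)CC[C@]2(C)O[C@@H]2[C@@H]2OC(=O)C(COC(C)=O)=C21 | target

Total step count: 20
Longest linear sequence: 15 steps (8 to 27, steps 6–20)

Steps most likely to fail

Step 16. CO insertion may be outrun by direct transfer of the alkyl group. The borane may be lost by protodeboronation or by β-hydride elimination after transmetalation. Intermolecular coupling may also compete with ring closure. The fallback sets out from 21 and closes the ring by a Nozaki–Hiyama–Kishi reaction, which is known chemistry. Reductive carbonylation of the B-alkyl-9-BBN (CO, K[HB(OiPr)3], THF, then buffered H2O2) would give the one-carbon-homologated C1 aldehyde F1. CrCl2 with catalytic NiCl2 at high dilution would join C1 to C10 and give the ten-membered C1 allylic alcohol F2. Dess–Martin oxidation would bring the route back at 23.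

Step 10. The carbenoid may lose its geometry by equilibration or decay by α-elimination, and facial selectivity in the addition to the epoxy aldehyde may be poor. In the fallback C6 is set by hydride delivery instead of by carbon–carbon bond formation. It sets out from 4, where Pinnick oxidation would give the epoxy acid F3 and EDC coupling with MeNHOMe·HCl the Weinreb amide F4. Acylation of carbenoid 13 (from 12) would give the (Z)-bromo enone F5. Chelation-controlled reduction of this α,β-epoxy ketone with Zn(BH4)2, which is known to favour erythro epoxy alcohols, would come back to the route at 14.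

Step 17. Protonation of the macrocyclic enolate may show poor facial selectivity, and base-induced correction risks deprotonation at C6–H with opening of the oxirane. In the fallback the C10–H bond is formed by catalyst-controlled syn addition of H2 rather than by enolate protonation. It sets out from 23, where asymmetric hydrogenation of the α-methyl enone with [Ir(cod){(S)-tBu-PHOX}]B[3,5-(CF3)2C6H3]4 (either ligand enantiomer, as required) under H2 in CH2Cl2 would leave the tetrasubstituted butenolide alkene untouched. It comes back directly at 24.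

Further compounds
F1 | step 16 | C1 aldehyde with C10 (Z)-vinyl iodide (4S,5R,6R,8R) | O=CCC[C@]1(C)O[C@@H]1[C@@H]1OC(=O)C(CO[Si](C)(C)C(C)(C)C)=C1[C@H](O[Si](C)(C)C(C)(C)C)/C=C(/C)I
F2 | step 16 | ten-membered C1 allylic alcohol, both C1 epimers (4S,5R,6R,8R; 9Z) | CC(C)(C)[Si](C)(C)O[C@@H]1/C=C(/C)C(O)CC[C@]2(C)O[C@@H]2[C@@H]2OC(=O)C(CO[Si](C)(C)C(C)(C)C)=C21
F3 | step 10 | (2S,3S)-3-ethenyl-3-methyloxirane-2-carboxylic acid | C=C[C@]1(C)O[C@@H]1C(=O)O
F4 | step 10 | (2S,3S)-3-ethenyl-N-methoxy-N,3-dimethyloxirane-2-carboxamide | C=C[C@]1(C)O[C@@H]1C(=O)N(C)OC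
F5 | step 10 | (Z)-bromo enone, C6 ketone analogue of 14 | C=C[C@]1(C)O[C@@H]1C(=O)/C(Br)=C(\CO)CO[Si](C)(C)C(C)(C)C
F0 | step 17 | none | none
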